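Free catalyst plus spent catalyst always adds up to the charge, and the proposed steps take one target for each spent catalyst. So in ash the whole charge can cost 0.400 % of the substrate charged as target, less than the scatter of a reading. We therefore ask where the substrate goes.

| flask | substrate | free catalyst | temperature | remark | time |
|---|---|---|---|---|---|
| ash | 1 M | 4 mM | 82 °C | run made earlier |  |
| larch | 1.5 M | 4 mM | 110 °C | run made earlier |  |
| alder | 2 M | 6 mM | 82 °C | run made earlier |  |
| teal | 2.0 M | 4.0 mM | 95 °C |  | 5.0 min |
| blue | 2.0 M | 4.0 mM | 70 °C |  | 5.0 min |
| violet | 2.0 M | 4.0 mM |  | at 120 °C until 2.5 min, from then on at 70 °C | 5.0 min |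
| green | 2.0 M | 4.0 mM | 120 °C |  | 5.0 min |

| run | time / min | target / % | substrate / % |
|---|---|---|---|
| ash | 0.833 | 15.2 | 9.1 |
| ash | 1.50 | 16.4 | 4.4 |
| ash | 2.50 | 17.2 | 3.1 |
| ash | 5.00 | 20.2 | 1.3 |
| ash | 10.0 | 17.5 | 0.8 |
| larch | 0.200 | 3.6 | 5.1 |
| larch | 0.417 | 5.4 | 1.8 |
| larch | 0.667 | 6.6 | 0.1 |
| larch | 1.33 | 6.9 | 1.1 |
| larch | 2.50 | 7.5 | 0.2 |
| alder | 2.00 | 13.8 | 0.1 |
| alder | 4.00 | 14.5 | 2.0 |
| alder | 6.00 | 12.6 | 1.2 |
| alder | 8.00 | 16.0 | 0.6 |
| alder | 10.0 | 15.1 | 1.3 |

(readings scatter by 1 percentage point)

- a species is counted by the substrate in it: one side product or self-condensation product counts as two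
- steps that have been proposed: substrate + free catalyst -> free catalyst + target; substrate + target -> side product; 2 substrate -> self-condensation product; free catalyst + target -> spent catalyst

- the flask with the highest amount of target, in percent of the substrate charged ("all alike" if they lie within 1.5 percentage points) (teal / blue / violet / green / all alike)
- final target, as a percentage of the substrate charged, in teal
- final target, as a percentage of the substrate charged, in blue
- final target, as a percentage of the substrate charged, in violet
- final target, as a percentage of the substrate charged, in green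

In ash the last three target readings average 18.3 %, with 0.8 % substrate at the end, so the rest left by another route. The catalysed step goes as [free catalyst][substrate], self-condensation as [substrate]². Divide one rate by the other and time cancels. With s the fraction of substrate left, the share becoming target is 1/(1 + rs), where r = q[substrate]/[free catalyst], taken at the start. We assume [free catalyst] holds at its charge while substrate lasts. Adding the shares as s falls to zero gives Y = ln(1 + r)/r.

Solving this by trial for ash gives r = 15.3, so q = 0.0611. This q is what we carry: the selectivity factor, substrate use by self-condensation over catalysed use at equal concentrations.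

Does it hold at another charge? For alder it gives r = 20.4 and Y = 15.0 %, against a mean target reading of 14.4 %.

How does q move with temperature? Larch's last three target readings average 7.00 %, which gives r = 58.4 and q = 0.156. That is a slope of 4550 K in 1/T.

Our reckoning then gives r = 19.5 and 15.5 % for blue, r = 48.0 and 8.11 % for teal, and r = 105 and 4.43 % for green. Larch, cooler and more dilute than violet before its change, read 0.2 % substrate at 2.50 min, the time of that change, so we give violet green's number. Blue leads teal by 7.4 percentage points, more than the margin.

The forecast names blue, with 8 % for teal, 13.5 % for blue, 4.6 % for violet and 4.5 % for green: “So self-condensation has the higher activation energy”. Its widest gap from our reckoning is in blue, where it stands lower than our 15.5 %, by 2 points.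

    substrate + free catalyst → free catalyst + target (k = 1.54 M⁻¹ s⁻¹, Ea = 40.0 kJ mol⁻¹)
    substrate + target → side product (k = 5.51 × 10⁻⁴ M⁻¹ s⁻¹, Ea = 64.0 kJ mol⁻¹)
    2 substrate → self-condensation product (k = 0.0278 M⁻¹ s⁻¹, Ea = 76.0 kJ mol⁻¹)
    free catalyst + target → spent catalyst (k = 0.00300 M⁻¹ s⁻¹, Ea = 83.0 kJ mol⁻¹)
    (constants at 70 °C)

The flask with the highest target is blue, at 14.8 %, followed by teal at 8.31 %, violet at 4.59 % and green at 4.56 %. Blue still holds 1.1 % of its substrate at 5.00 min, and after 50.0 min its target stands at 15.5 %, against our 15.5 %. Carried to blue's charge run at 85 °C, q gives r = 34.0 and Y = 10.5 %, and that neighbour flask holds 10.6 % of target at 5.00 min.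

The earlier runs and the new flask were computed for substances that don't exist; the scatter is artificial.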